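**Plan**
- Retrosynthesis: after removal of the neopentyl and benzyl groups, ring A is cut at C4a–C5 and C6–C7. This is possible because ring A shares its C4a–C8a bond with the pyranone (ring C), so that this C=C can end a dienylketene whose carbonyl carbon is the hydroxylated C5 and whose central carbon C6 carries sulfur.
- The ketene is traced to diazo keto sulfonate 15 (Wolff shift of C7 from C5 to C6). 15 is cut at C7=C8 into pyranone aldehyde 6 and keto sulfonate 11, and 11 at its CO–CH2S bond into ethyl benzyloxyacetate and neopentyl mesylate.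
- Forward: ring B is bought with dione 1, ring C closes in step 1, the chain is joined in steps 6–7, ring A closes last in step 10, and two deprotections finish.
- Stereochemistry: the target has no stereocentre. The only element that matters, the E geometry of C7=C8 in 15, comes from the sensitised isomerisation of step 8.

Key step: step 10

Remark: compounds 1, 2, 7, 8 and 10 are taken as catalogue chemicals; flavone numbering (C2 to C8a) is used for the atoms of all intermediates.

Step 1
Reactants: 1 1-(4-methoxyphenyl)butane-1,3-dione; 2 diethyl oxalate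
Product: 4 ethyl 6-(4-methoxyphenyl)-4-oxo-4H-pyran-2-carboxylate, via triketo ester 3 (not isolated)
Conditions: NaOEt (2.2 equiv), EtOH, 0 °C to rt; then conc. HCl, EtOH, reflux
Reagents that add atoms: none
Why: Crossed Claisen condensation of the diketone (through its dianion) at the terminal methyl group with non-enolisable diethyl oxalate gives triketo ester 3, whose acid-catalysed cyclodehydration, the classical comanic ester synthesis, closes the 4-pyranone.

Step 2
Reactants: 4 ethyl 6-(4-methoxyphenyl)-4-oxo-4H-pyran-2-carboxylate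
Product: 5 2-(hydroxymethyl)-6-(4-methoxyphenyl)-4H-pyran-4-one
Conditions: NaBH4 (1.5 equiv), MeOH, 0 °C; then 1 M HCl
Reagents that add atoms: none
Why: Borohydride reduction of an activated ester, as with chromone-2-carboxylates: the ester on the electron-poor pyranone C2 should be reduced chemoselectively while the vinylogous-ester ring carbonyl is left alone.

Step 3
Reactants: 5 2-(hydroxymethyl)-6-(4-methoxyphenyl)-4H-pyran-4-one
Product: 6 6-(4-methoxyphenyl)-4-oxo-4H-pyran-2-carbaldehyde
Conditions: Dess–Martin periodinane (1.2 equiv), CH2Cl2, rt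
Reagents that add atoms: none
Why: Dess–Martin oxidation of the primary allylic-type alcohol should stop at the aldehyde, and the non-aqueous conditions deliver the easily hydrated pyranone carbaldehyde water-free.

Step 4
Reactants: 7 neopentyl alcohol (2,2-dimethylpropan-1-ol); 8 methanesulfonyl chloride
Product: 9 neopentyl methanesulfonate
Conditions: Et3N, CH2Cl2, 0 °C
Reagents that add atoms: none
Why: Mesylation of a primary alcohol through the sulfene pathway; the neopentyl ester is chosen because its SN2-inert carbon should carry the sulfonate through base, acid, light and hydrogenation.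

Step 5
Reactants: 9 neopentyl methanesulfonate; 10 ethyl benzyloxyacetate
Product: 11 neopentyl 3-(benzyloxy)-2-oxopropane-1-sulfonate
Conditions: 9 (2.2 equiv), n-BuLi (2.1 equiv), THF, −78 °C; then 10 (1.0 equiv), −78 to −30 °C; aq. HCl
Reagents that add atoms: none
Why: Claisen-type C-acylation of the α-lithio sulfonate by the ester, in which the second equivalent of carbanion takes up the acidic proton of the β-keto sulfonate formed and so prevents over-addition.

Step 6
Reactants: 11 neopentyl 3-(benzyloxy)-2-oxopropane-1-sulfonate; 6 6-(4-methoxyphenyl)-4-oxo-4H-pyran-2-carbaldehyde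
Product: 12 neopentyl 3-(benzyloxy)-4-hydroxy-4-[6-(4-methoxyphenyl)-4-oxo-4H-pyran-2-yl]-2-oxobutane-1-sulfonate (mixture of racemic syn/anti diastereomers)
Conditions: LiN(i-Pr)2 (2.2 equiv), THF, −78 to −20 °C; then 6, −78 °C; AcOH quench
Reagents that add atoms: none
Why: Weiler-type dianion aldol addition, known for β-keto esters and β-keto sulfones: double deprotonation makes the benzyloxy-bearing γ-carbon the more nucleophilic site, which should add to the highly electrophilic non-enolisable aldehyde; both new stereocentres form unselectively and are erased in step 7.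

Step 7
Reactants: 12 neopentyl 3-(benzyloxy)-4-hydroxy-4-[6-(4-methoxyphenyl)-4-oxo-4H-pyran-2-yl]-2-oxobutane-1-sulfonate
Product: 13 neopentyl (3Z)-3-(benzyloxy)-4-[6-(4-methoxyphenyl)-4-oxo-4H-pyran-2-yl]-2-oxobut-3-ene-1-sulfonate
Conditions: p-TsOH·H2O (10 mol %), toluene, 4 Å MS, 80 °C
Reagents that add atoms: none
Why: Acid-catalysed aldol dehydration through the enol gives the conjugated α-benzyloxy enone under thermodynamic control, which should favour the Z isomer with pyranone and acyl group trans.

Step 8
Reactants: 13 neopentyl (3Z)-3-(benzyloxy)-4-[6-(4-methoxyphenyl)-4-oxo-4H-pyran-2-yl]-2-oxobut-3-ene-1-sulfonate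
Product: 14 neopentyl (3E)-3-(benzyloxy)-4-[6-(4-methoxyphenyl)-4-oxo-4H-pyran-2-yl]-2-oxobut-3-ene-1-sulfonate
Conditions: thioxanthen-9-one (10 mol %), degassed MeCN, 405 nm LEDs, rt; chromatography, recovered 13 resubmitted
Reagents that add atoms: none
Why: Triplet-sensitised E/Z photoisomerisation of a polarised trisubstituted alkene, as with cinnamates and enones: the E isomer, whose acyl group is twisted out of conjugation by the cis pyranone, is the poorer energy acceptor and should accumulate in the photostationary mixture.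

Step 9
Reactants: 14 neopentyl (3E)-3-(benzyloxy)-4-[6-(4-methoxyphenyl)-4-oxo-4H-pyran-2-yl]-2-oxobut-3-ene-1-sulfonate
Product: 15 neopentyl (3E)-3-(benzyloxy)-1-diazo-4-[6-(4-methoxyphenyl)-4-oxo-4H-pyran-2-yl]-2-oxobut-3-ene-1-sulfonate
Conditions: 4-acetamidobenzenesulfonyl azide (1.2 equiv), Et3N (1.5 equiv), MeCN, 0 °C to rt, dark
Reagents that add atoms: 4-acetamidobenzenesulfonyl azide, CC(=O)Nc1ccc(cc1)S(=O)(=O)N=[N+]=[N-]
Why: Regitz diazo transfer to the activated methylene between ketone and sulfonate, the standard entry to α-diazo β-keto sulfonyl compounds, run cold and dark so that the alkene geometry is kept.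

Step 10
Reactants: 15 neopentyl (3E)-3-(benzyloxy)-1-diazo-4-[6-(4-methoxyphenyl)-4-oxo-4H-pyran-2-yl]-2-oxobut-3-ene-1-sulfonate
Product: 18 neopentyl 7-(benzyloxy)-5-hydroxy-2-(4-methoxyphenyl)-4-oxo-4H-chromene-6-sulfonate, via sulfonyl dienylketene 16 (not isolated), via cyclohexadienone 17 (not isolated)
Conditions: hν (365 nm LEDs), anhydrous degassed CH2Cl2 (5 mM), 20 °C; then 40 °C, dark
Reagents that add atoms: none
Why: Proposed new method: excitation of the s-Z diazo ketone should expel N2 with 1,2-shift of the alkenyl carbon C7 from C5 to C6 (Wolff rearrangement), giving sulfonyl dienylketene 16 in which the ketene C5=C6, the enol ether C7=C8 and the pyranone C8a=C4a form a cis-hexatriene. This triene should close ring A by thermal disrotatory six-electron electrocyclisation, the electrophilic ketene carbon C5 bonding to the nucleophilic pyranone carbon C4a, and the doubly activated C4a–H of dienone 17 should enolise at once to the aromatic 5-hydroxy compound, so the C4a stereocentre of 17 is transient and none remains. The closest known reactions are the photochemical Wolff rearrangement of α′-diazo enones to vinylketenes and the six-electron closure of dienylketenes to phenols that ends the Danheiser benzannulation; new here are the sulfonate on the carbon that receives the migrating group and a 4-pyranone C=C as the third π bond. Regiochemistry needs no control, because the chain fixes sulfur at C6 between the ketene-derived C5 oxygen and the C7 benzyloxy group and O1 already sits on C8a, so no 8-sulfonate can arise. What must be secured is the E geometry that holds ketene and pyranone cis (set in step 8 and replenished by photoequilibration under the lamp) and the absence of traps for the ketene, met by dry, dilute, aprotic solution; the chelated 5-hydroxy-4-keto unit of the product should dissipate further excitation by proton transfer.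

Step 11
Reactants: 18 neopentyl 7-(benzyloxy)-5-hydroxy-2-(4-methoxyphenyl)-4-oxo-4H-chromene-6-sulfonate
Product: 19 neopentyl 5,7-dihydroxy-2-(4-methoxyphenyl)-4-oxo-4H-chromene-6-sulfonate
Conditions: H2 (1 atm), 10% Pd/C, EtOAc–THF, rt
Reagents that add atoms: none
Why: Catalytic hydrogenolysis of the aryl benzyl ether, under which the flavone C2=C3 bond, the sulfonate ester and the aryl methyl ether are not expected to react at one atmosphere of H2.

Step 12
Reactants: 19 neopentyl 5,7-dihydroxy-2-(4-methoxyphenyl)-4-oxo-4H-chromene-6-sulfonate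
Product: 21 niruriflavone (5,7-dihydroxy-2-(4-methoxyphenyl)-4-oxo-4H-chromene-6-sulfonic acid), via tetramethylammonium sulfonate 20 (not isolated)
Conditions: Me4NCl (5 equiv), DMF, 160 °C; then aq. HCl, C18 reversed-phase chromatography
Reagents that add atoms: none
Why: SN2 dealkylation of the neopentyl sulfonate by chloride in hot DMF, the established unmasking of neopentyl-protected sulfonic acids, followed by protonation of the salt; heating is stopped at full conversion to limit chloride attack on the 4′-methyl ether.

**Compound list**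
1 | 1-(4-methoxyphenyl)butane-1,3-dione | COc1ccc(cc1)C(=O)CC(C)=O | starting material
2 | diethyl oxalate | CCOC(=O)C(=O)OCC | starting material
3 | ethyl 6-(4-methoxyphenyl)-2,4,6-trioxohexanoate | CCOC(=O)C(=O)CC(=O)CC(=O)c1ccc(OC)cc1 | intermediate (not isolated)
4 | ethyl 6-(4-methoxyphenyl)-4-oxo-4H-pyran-2-carboxylate | CCOC(=O)c1cc(=O)cc(o1)-c1ccc(OC)cc1 | intermediate
5 | 2-(hydroxymethyl)-6-(4-methoxyphenyl)-4H-pyran-4-one | COc1ccc(cc1)-c1cc(=O)cc(CO)o1 | intermediate
6 | 6-(4-methoxyphenyl)-4-oxo-4H-pyran-2-carbaldehyde | COc1ccc(cc1)-c1cc(=O)cc(C=O)o1 | intermediate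
7 | neopentyl alcohol (2,2-dimethylpropan-1-ol) | CC(C)(C)CO | starting material
8 | methanesulfonyl chloride | CS(=O)(=O)Cl | starting material
9 | neopentyl methanesulfonate | CC(C)(C)COS(C)(=O)=O | intermediate
10 | ethyl benzyloxyacetate | CCOC(=O)COCc1ccccc1 | starting material
11 | neopentyl 3-(benzyloxy)-2-oxopropane-1-sulfonate | CC(C)(C)COS(=O)(=O)CC(=O)COCc1ccccc1 | intermediate
12 | neopentyl 3-(benzyloxy)-4-hydroxy-4-[6-(4-methoxyphenyl)-4-oxo-4H-pyran-2-yl]-2-oxobutane-1-sulfonate, mixture of racemic syn and anti diastereomers (no configuration assigned) | COc1ccc(cc1)-c1cc(=O)cc(o1)C(O)C(OCc1ccccc1)C(=O)CS(=O)(=O)OCC(C)(C)C | intermediate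
13 | neopentyl (3Z)-3-(benzyloxy)-4-[6-(4-methoxyphenyl)-4-oxo-4H-pyran-2-yl]-2-oxobut-3-ene-1-sulfonate | COc1ccc(cc1)-c1cc(=O)cc(o1)/C=C(\OCc1ccccc1)C(=O)CS(=O)(=O)OCC(C)(C)C | intermediate
14 | neopentyl (3E)-3-(benzyloxy)-4-[6-(4-methoxyphenyl)-4-oxo-4H-pyran-2-yl]-2-oxobut-3-ene-1-sulfonate | COc1ccc(cc1)-c1cc(=O)cc(o1)/C=C(/OCc1ccccc1)C(=O)CS(=O)(=O)OCC(C)(C)C | intermediate
15 | neopentyl (3E)-3-(benzyloxy)-1-diazo-4-[6-(4-methoxyphenyl)-4-oxo-4H-pyran-2-yl]-2-oxobut-3-ene-1-sulfonate | COc1ccc(cc1)-c1cc(=O)cc(o1)/C=C(/OCc1ccccc1)C(=O)C(=[N+]=[N-])S(=O)(=O)OCC(C)(C)C | intermediate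
16 | neopentyl (3E)-3-(benzyloxy)-4-[6-(4-methoxyphenyl)-4-oxo-4H-pyran-2-yl]-1-oxobuta-1,3-diene-2-sulfonate | COc1ccc(cc1)-c1cc(=O)cc(o1)/C=C(/OCc1ccccc1)C(=C=O)S(=O)(=O)OCC(C)(C)C | intermediate (not isolated)
17 | neopentyl 7-(benzyloxy)-2-(4-methoxyphenyl)-4,5-dioxo-4a,5-dihydro-4H-chromene-6-sulfonate, racemic at C4a | COc1ccc(cc1)C1=CC(=O)C2C(=O)C(=C(OCc3ccccc3)C=C2O1)S(=O)(=O)OCC(C)(C)C | intermediate (not isolated)
18 | neopentyl 7-(benzyloxy)-5-hydroxy-2-(4-methoxyphenyl)-4-oxo-4H-chromene-6-sulfonate | COc1ccc(-c2cc(=O)c3c(O)c(S(=O)(=O)OCC(C)(C)C)c(OCc4ccccc4)cc3o2)cc1 | intermediate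
19 | neopentyl 5,7-dihydroxy-2-(4-methoxyphenyl)-4-oxo-4H-chromene-6-sulfonate | COc1ccc(-c2cc(=O)c3c(O)c(S(=O)(=O)OCC(C)(C)C)c(O)cc3o2)cc1 | intermediate
20 | tetramethylammonium 5,7-dihydroxy-2-(4-methoxyphenyl)-4-oxo-4H-chromene-6-sulfonate | COc1ccc(-c2cc(=O)c3c(O)c(S(=O)(=O)[O-])c(O)cc3o2)cc1.C[N+](C)(C)C | intermediate (not isolated)
21 | niruriflavone, 5,7-dihydroxy-2-(4-methoxyphenyl)-4-oxo-4H-chromene-6-sulfonic acid | COc1ccc(-c2cc(=O)c3c(O)c(S(=O)(=O)O)c(O)cc3o2)cc1 | target

**Totals**
Total steps: 12. Longest linear sequence: 10 steps (from 1 through steps 1–3 and 6–12); the side chain (steps 4 and 5) joins at step 6.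

**Steps most likely to fail**

Step 10 (the proposed new method).
- What may go wrong: the photogenerated carbene may insert into C–H bonds of the neopentyl group or the solvent before it rearranges. The ketene may be intercepted by moisture, by the phenol already formed, or by dimerisation faster than it closes. The alkene may also drift under the lamp to the geometry whose ketene cannot cyclise.
- Fallback with known chemistry, from 15 back to 18: 15 is photolysed in THF–water, so that the Wolff ketene is trapped deliberately as an acid (Arndt–Eistert-type). This should give (3E)-3-(benzyloxy)-2-[(2,2-dimethylpropoxy)sulfonyl]-4-[6-(4-methoxyphenyl)-4-oxo-4H-pyran-2-yl]but-3-enoic acid F1. Heating F1 with Ac2O and NaOAc (Stobbe-type cyclodehydration) should let the mixed anhydride acylate the nucleophilic pyranone C3, while the enolisable C–H next to sulfur lets the double bond equilibrate, so geometry no longer limits ring closure. The product would be neopentyl 5-acetoxy-7-(benzyloxy)-2-(4-methoxyphenyl)-4-oxo-4H-chromene-6-sulfonate F2. Methanolysis of the aryl acetate (K2CO3, MeOH, rt) returns to the route at 18.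

Step 8.
- What may go wrong: the photostationary state may stay on the side of the Z isomer, the excited pyranone may dimerise or rearrange, or the E isomer may relax on handling.
- Fallback, from 13 back to 15 and 18: the geometry is no longer set beforehand. 13 is taken through the diazo transfer of step 9 to neopentyl (3Z)-3-(benzyloxy)-1-diazo-4-[6-(4-methoxyphenyl)-4-oxo-4H-pyran-2-yl]-2-oxobut-3-ene-1-sulfonate F3. F3 is irradiated with a Pyrex-filtered medium-pressure mercury lamp (300–400 nm) in dry CH2Cl2. Direct excitation of the enone should interconvert F3 and 15 in the flask, and only 15 can funnel through 16 and 17 to 18, where the route is rejoined.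

Step 6.
- What may go wrong: the second deprotonation may be incomplete, so that the monoanion only shuttles protons. The dianion may attack the pyranone ring in place of the aldehyde, or the aldol may revert on work-up.
- Fallback, from 6 back to 13 (compounds 11 and 12 and steps 5–7 are bypassed): the alkene is made by olefination and the sulfonate carbon is added afterwards. Ethyl 2-(benzyloxy)-2-(diethoxyphosphoryl)acetate F4 is prepared from benzyl alcohol and ethyl diazo(diethoxyphosphoryl)acetate by Rh2(OAc)4-catalysed O–H insertion. Horner–Wadsworth–Emmons reaction of F4 with 6 (LiCl, DBU, MeCN) should give ethyl (2Z)-2-(benzyloxy)-3-[6-(4-methoxyphenyl)-4-oxo-4H-pyran-2-yl]prop-2-enoate F5; either geometry serves, since step 8 follows. Claisen acylation of lithiated 9 (2.2 equiv, n-BuLi, THF, −78 °C) with F5 then delivers 13.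

Further compounds
F1 | step 10 | (3E)-3-(benzyloxy)-2-[(2,2-dimethylpropoxy)sulfonyl]-4-[6-(4-methoxyphenyl)-4-oxo-4H-pyran-2-yl]but-3-enoic acid, racemic | COc1ccc(cc1)-c1cc(=O)cc(o1)/C=C(/OCc1ccccc1)C(C(=O)O)S(=O)(=O)OCC(C)(C)C
F2 | step 10 | neopentyl 5-acetoxy-7-(benzyloxy)-2-(4-methoxyphenyl)-4-oxo-4H-chromene-6-sulfonate | COc1ccc(-c2cc(=O)c3c(OC(C)=O)c(S(=O)(=O)OCC(C)(C)C)c(OCc4ccccc4)cc3o2)cc1
F3 | step 8 | neopentyl (3Z)-3-(benzyloxy)-1-diazo-4-[6-(4-methoxyphenyl)-4-oxo-4H-pyran-2-yl]-2-oxobut-3-ene-1-sulfonate | COc1ccc(cc1)-c1cc(=O)cc(o1)/C=C(\OCc1ccccc1)C(=O)C(=[N+]=[N-])S(=O)(=O)OCC(C)(C)C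
F4 | step 6 | ethyl 2-(benzyloxy)-2-(diethoxyphosphoryl)acetate | CCOC(=O)C(OCc1ccccc1)P(=O)(OCC)OCC
F5 | step 6 | ethyl (2Z)-2-(benzyloxy)-3-[6-(4-methoxyphenyl)-4-oxo-4H-pyran-2-yl]prop-2-enoate | CCOC(=O)/C(OCc1ccccc1)=C/c1cc(=O)cc(o1)-c1ccc(OC)cc1
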